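**Assumptions (stated once):** (i) TIPSCl silylates the less hindered 4-OH of 2-methylhydroquinone preferentially, and the minor regioisomer is removed by chromatography. (ii) The Trost ligand enantiomer is the one that gives the (S)-aryl ether 8, which corresponds to (R)-sargachromenol. If the opposite sense is observed, the other ligand enantiomer is used.

## Retrosynthesis
1. The acid comes from a (Z)-selective Ando HWE of the C7′ aldehyde with an α-homoprenyl diaryl phosphonoacetate, followed by ester and silyl cleavage.
2. The E-trisubstituted C3′=C4′ alkene and the C7′ carbon come from a Johnson–Claisen rearrangement of an isopropenyl carbinol, which is made from the propanal side chain.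
3. The propanal comes from a Wittig homologation of the chromene aldehyde followed by chemoselective enzymatic C=C reduction of the enal.
4. The only ring, the 2H-chromene, is formed by RCM after the quaternary C2 centre has been set by Pd-catalysed asymmetric allylic etherification (DYKAT) of isoprene monoxide with an o-vinylphenol.
5. C2 is set at step 6 and the ring is closed at step 7. Nothing later touches C2.

## Route

**Step 1**
Reactants: 1 2-methylbenzene-1,4-diol
Product: 2 4-(triisopropylsilyloxy)-2-methylphenol
Conditions: TIPSCl (0.95 equiv), imidazole, DMF, 0 °C→rt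
Reagents that add atoms: TIPSCl, CC(C)[Si](Cl)(C(C)C)C(C)C
Why: The bulky silyl chloride reacts at the unhindered OH (chemoselective silylation). This leaves the OH ortho to the methyl group free for the later etherification.

**Step 2**
Reactants: 2
Product: 3 2-hydroxy-3-methyl-5-(TIPSO)benzaldehyde
Conditions: MgCl2, Et3N, (CH2O)n, MeCN, 80 °C
Reagents that add atoms: paraformaldehyde, C=O
Why: Casnati–Skattebøl Mg-phenoxide ortho-formylation goes to the only free ortho position.

**Step 3**
Reactants: 3
Product: 4 4-(TIPSO)-2-methyl-6-vinylphenol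
Conditions: Ph3PCH3Br (2.5 equiv), KOtBu (5 equiv), THF, 0 °C→rt
Reagents that add atoms: methyltriphenylphosphonium bromide, C[P+](c1ccccc1)(c1ccccc1)c1ccccc1.[Br-]
Why: Wittig methylenation. The extra base covers the phenol OH. The product is used promptly because o-hydroxystyrenes polymerise.

**Step 4**
Reactants: 5 isoprene
Product: 6 1-bromo-2-methylbut-3-en-2-ol
Conditions: NBS, THF/H2O 1:1, 0 °C
Reagents that add atoms: NBS, O=C1CCC(=O)N1Br; water, O
Why: Markovnikov bromohydrin formation at the more substituted alkene gives the tertiary alcohol.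

**Step 5**
Reactants: 6
Product: 7 2-methyl-2-vinyloxirane (racemic)
Conditions: 30% aq. KOH, 0 °C→rt, then distil
Reagents that add atoms: none (loses HBr)
Why: Intramolecular Williamson epoxide closure. The racemate is acceptable because the Pd π-allyl intermediate racemises (DYKAT).

**Step 6**
Reactants: 4 and 7
Product: 8 (2S)-2-{[2-methyl-4-(TIPSO)-6-vinylphenyl]oxy}-2-methylbut-3-en-1-ol
Conditions: Pd2(dba)3·CHCl3 (2.5 mol%), (R,R)-Trost DACH-phenyl ligand (7.5 mol%), CH2Cl2, 23 °C, 24 h
Reagents that add atoms: none (catalysts only)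
Why: Pd-catalysed asymmetric allylic alkylation with dynamic kinetic asymmetric transformation (Trost). The phenoxide attacks the tertiary terminus of the racemising π-allyl, so the ligand sets the quaternary aryl-ether centre (first and only stereocentre).

**Step 7**
Reactants: 8
Product: 9 [(2S)-2,8-dimethyl-6-(TIPSO)-2H-chromen-2-yl]methanol
Conditions: Grubbs II (5 mol%), CH2Cl2 (0.01 M), 40 °C
Reagents that add atoms: none (loses ethylene)
Why: Ring-closing metathesis of the styrene and the quaternary vinyl group forms the 6-membered 2H-chromene. C2 is not involved in the bond changes.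

**Step 8**
Reactants: 9
Product: 10 (2S)-2,8-dimethyl-6-(TIPSO)-2H-chromene-2-carbaldehyde
Conditions: DMP, NaHCO3, CH2Cl2, 0 °C→rt
Reagents that add atoms: none
Why: Mild Dess–Martin oxidation. The aldehyde has no α-H, so C2 cannot epimerise.

**Step 9**
Reactants: 10
Product: 11 (2E)-3-[(2S)-2,8-dimethyl-6-(TIPSO)-2H-chromen-2-yl]prop-2-enal
Conditions: Ph3P=CHCHO (3 equiv), PhCO2H (cat.), toluene, 100 °C, 36 h
Reagents that add atoms: (formylmethylene)triphenylphosphorane, O=CC=P(c1ccccc1)(c1ccccc1)c1ccccc1
Why: Wittig homologation with a stabilised ylide gives the E-enal (two-carbon extension, C2′–C3′).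

**Step 10**
Reactants: 11
Product: 12 3-[(2R)-2,8-dimethyl-6-(TIPSO)-2H-chromen-2-yl]propanal
Conditions: ene-reductase (Old Yellow Enzyme family, e.g. OYE2), NADP+ (1 mol%), glucose (3 equiv), glucose dehydrogenase, KPi pH 7.0/DMSO 85:15, 30 °C, 24 h, dark
Reagents that add atoms: none (adds only H2, supplied by glucose via NADPH)
Why: The flavin-dependent ene-reductase reduces only the activated enal C=C and leaves the chromene C3=C4 and the aryl silyl ether untouched. No new stereocentre forms, and C2 is untouched.

**Step 11**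
Reactants: 12
Product: 13 1-[(2R)-chromen-2-yl]-4-methylpent-4-en-3-ol, i.e. C=C(C)C(O)CC–chromene (mixture at the carbinol carbon)
Conditions: isopropenylMgBr (2 equiv), THF, −78→0 °C
Reagents that add atoms: isopropenylmagnesium bromide, C=C(C)[Mg]Br
Why: Grignard 1,2-addition. The carbinol centre is destroyed in step 12, so its configuration is irrelevant.

**Step 12**
Reactants: 13
Product: 14 ethyl (E)-4-methyl-6-[(2R)-chromen-2-yl]hex-4-enoate, i.e. EtO2CCH2CH2C(CH3)=CHCH2CH2–chromene
Conditions: MeC(OEt)3 (10 equiv), EtCO2H (5 mol%), 140 °C, sealed tube, 1 h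
Reagents that add atoms: triethyl orthoacetate, CC(OCC)(OCC)OCC
Why: Johnson–Claisen [3,3] rearrangement through a chair transition state with the chain equatorial gives the E-trisubstituted alkene (C3′=C4′) and adds C6′–C7′.

**Step 13**
Reactants: 14
Product: 15 (E)-4-methyl-6-[(2R)-chromen-2-yl]hex-4-en-1-ol
Conditions: LiAlH4, THF, 0 °C
Reagents that add atoms: none (adds H only)
Why: Ester reduction. The alkenes and the aryl silyl ether are inert at 0 °C.

**Step 14**
Reactants: 15
Product: 16 (E)-4-methyl-6-[(2R)-chromen-2-yl]hex-4-enal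
Conditions: DMP, NaHCO3, CH2Cl2, 0 °C→rt
Reagents that add atoms: none
Why: Mild oxidation stops at the aldehyde, with no alkene isomerisation.

**Step 15**
Reactants: 17 triethyl phosphonoacetate and 18 5-bromo-2-methylpent-2-ene
Product: 19 ethyl 2-(diethoxyphosphoryl)-6-methylhept-5-enoate
Conditions: NaH, THF, 0 °C; then 18, cat. NaI, reflux
Reagents that add atoms: none (both partners are the numbered reactants)
Why: Phosphonate enolate SN2 alkylation at a primary bromide installs the homoprenyl side chain.

**Step 16**
Reactants: 19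
Product: 20 ethyl 2-(dichlorophosphoryl)-6-methylhept-5-enoate
Conditions: TMSBr, CH2Cl2, rt; evaporate; then (COCl)2, cat. DMF, CH2Cl2, rt
Reagents that add atoms: oxalyl chloride, O=C(Cl)C(=O)Cl
Why: Neutral TMSBr dealkylation followed by Vilsmeier-type chlorination gives the dichloride without generating HX that could add to the prenyl alkene. The dichloride is used crude.

**Step 17**
Reactants: 20
Product: 21 ethyl 2-[bis(2-methylphenoxy)phosphoryl]-6-methylhept-5-enoate (Ando reagent)
Conditions: o-cresol (2.2 equiv), Et3N, CH2Cl2, 0 °C→rt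
Reagents that add atoms: 2-methylphenol, Cc1ccccc1O
Why: Nucleophilic substitution at P(V) gives the diaryl phosphonate.

**Step 18**
Reactants: 16 and 21
Product: 22 ethyl (2Z,6E)-2-(4-methylpent-3-enyl)-6-methyl-8-[(2R)-chromen-2-yl]octa-2,6-dienoate
Conditions: 21 + NaH, THF, 0 °C; cool to −78 °C; add 16; −78→−20 °C
Reagents that add atoms: none (21 is the numbered reactant)
Why: Ando Z-selective Horner–Wadsworth–Emmons. The electron-poor diaryl phosphonate makes oxaphosphetane collapse fast and kinetically controlled, which places the ester cis to the aldehyde substituent and reproduces the (Z)-acid geometry of the target.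

**Step 19**
Reactants: 22
Product: 23 the TIPS-protected acid
Conditions: LiOH·H2O (10 equiv), THF/MeOH/H2O 1:1:1, 60 °C, 16 h; then citric acid to pH 4
Reagents that add atoms: none
Why: Saponification of the hindered ester. Hydroxide does not isomerise the alkene geometry.

**Step 20**
Reactants: 23
Product: 24 (R)-sargachromenol
Conditions: TBAF, AcOH (1:1), THF, 0 °C, under N2, in the dark
Reagents that add atoms: none
Why: Fluoride cleaves the aryl TIPS ether. The buffering acetic acid limits phenoxide oxidation and base-induced side reactions. Step 20 frees the 6-OH and gives the target.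

## Compound list
1 | 2-methylbenzene-1,4-diol | Cc1cc(O)ccc1O | starting material
2 | 4-(TIPSO)-2-methylphenol | Cc1cc(O[Si](C(C)C)(C(C)C)C(C)C)ccc1O | intermediate
3 | 2-hydroxy-3-methyl-5-(TIPSO)benzaldehyde | O=Cc1cc(O[Si](C(C)C)(C(C)C)C(C)C)cc(C)c1O | intermediate
4 | 4-(TIPSO)-2-methyl-6-vinylphenol | C=Cc1cc(O[Si](C(C)C)(C(C)C)C(C)C)cc(C)c1O | intermediate
5 | isoprene | C=CC(C)=C | starting material
6 | 1-bromo-2-methylbut-3-en-2-ol | BrCC(C)(O)C=C | intermediate
7 | 2-methyl-2-vinyloxirane (racemic) | C=CC1(C)CO1 | intermediate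
8 | (2S)-aryl ether alcohol | OC[C@](Oc1c(C)cc(O[Si](C(C)C)(C(C)C)C(C)C)cc1C=C)(C)C=C | intermediate
9 | [(2S)-chromen-2-yl]methanol | OC[C@]1(C)C=Cc2cc(O[Si](C(C)C)(C(C)C)C(C)C)cc(C)c2O1 | intermediate
10 | (2S)-chromene-2-carbaldehyde | O=C[C@]1(C)C=Cc2cc(O[Si](C(C)C)(C(C)C)C(C)C)cc(C)c2O1 | intermediate
11 | (E)-enal | O=C/C=C/[C@]1(C)C=Cc2cc(O[Si](C(C)C)(C(C)C)C(C)C)cc(C)c2O1 | intermediate
12 | (2R)-propanal | O=CCC[C@]1(C)C=Cc2cc(O[Si](C(C)C)(C(C)C)C(C)C)cc(C)c2O1 | intermediate
13 | isopropenyl carbinol | C=C(C)C(O)CC[C@]1(C)C=Cc2cc(O[Si](C(C)C)(C(C)C)C(C)C)cc(C)c2O1 | intermediate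
14 | ethyl (E)-hexenoate | CCOC(=O)CC/C(C)=C/CC[C@]1(C)C=Cc2cc(O[Si](C(C)C)(C(C)C)C(C)C)cc(C)c2O1 | intermediate
15 | primary alcohol | OCCC/C(C)=C/CC[C@]1(C)C=Cc2cc(O[Si](C(C)C)(C(C)C)C(C)C)cc(C)c2O1 | intermediate
16 | aldehyde | O=CCC/C(C)=C/CC[C@]1(C)C=Cc2cc(O[Si](C(C)C)(C(C)C)C(C)C)cc(C)c2O1 | intermediate
17 | triethyl phosphonoacetate | CCOC(=O)CP(=O)(OCC)OCC | starting material
18 | 5-bromo-2-methylpent-2-ene | CC(C)=CCCBr | starting material
19 | alkylated phosphonate | CCOC(=O)C(CCC=C(C)C)P(=O)(OCC)OCC | intermediate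
20 | dichlorophosphonate | CCOC(=O)C(CCC=C(C)C)P(=O)(Cl)Cl | intermediate
21 | Ando reagent | CCOC(=O)C(CCC=C(C)C)P(=O)(Oc1ccccc1C)Oc1ccccc1C | intermediate
22 | (Z)-ester | CC(C)=CCC/C(=C/CC/C(C)=C/CC[C@]1(C)C=Cc2cc(O[Si](C(C)C)(C(C)C)C(C)C)cc(C)c2O1)C(=O)OCC | intermediate
23 | TIPS-protected acid | CC(C)=CCC/C(=C/CC/C(C)=C/CC[C@]1(C)C=Cc2cc(O[Si](C(C)C)(C(C)C)C(C)C)cc(C)c2O1)C(=O)O | intermediate
24 | (R)-sargachromenol | CC(C)=CCC/C(=C/CC/C(C)=C/CC[C@]1(C)C=Cc2cc(O)cc(C)c2O1)C(=O)O | target

## Totals
Total steps: 20. Longest linear sequence: 15 (steps 1→2→3→6→7→8→9→10→11→12→13→14→18→19→20).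

## Three steps most likely to fail
1. **Step 6 (Pd-AAA onto a 2,6-disubstituted phenol).** The yield or ee may be low because the phenol is hindered.
   - Fallback: make racemic 9 with Pd(PPh3)4 (same etherification and RCM sequence), then resolve the primary alcohol by lipase-catalysed acetylation (vinyl acetate), keeping the (S)-alcohol.
2. **Step 10 (ene-reductase on the hindered, lipophilic enal).** The enzyme may show low turnover or poor solubility.
   - Fallback: from 10, run a HWE with triethyl phosphonoacetate, then Mg/MeOH conjugate reduction of the enoate, then DIBAL to give 12.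
3. **Step 18 (Z-selectivity of the α-alkyl Ando olefination).** A Z:E mixture that is hard to separate is possible.
   - Fallback: Peterson olefination of 16 with ethyl 2-(trimethylsilyl)-6-methylhept-5-enoate enolate. Separate the β-hydroxysilane diastereomers and eliminate with acid (anti) or KH (syn) to give the pure Z-alkene.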